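**Retrosynthetic overview**
- Feature: in ring A, C4a lies between C8a (bearing O1) and C5 (bearing OMe). An acyl cation at C4 tethered through O1 can reach only C4a or C8, and C8, para to the C5 methoxy group, is the faster site.
- Last disconnection: C8–H back to C8–Br, so bromine acts as a removable blocking group at C8.
- Key disconnection: C4–C4a of ring C, back to a (Z)-3-aryloxycinnamic acid. Ring C is the only ring formed; rings A and B are bought.
- The acid comes from O1–C2 bond formation (oxa-Michael addition of 2-bromo-4,5-dimethoxyphenol to an arylpropiolate) followed by ester hydrolysis.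
- The two partners come from bromination of 3,4-dimethoxyphenol para to its 3-methoxy group and from acylation of lithiated 3,4,5-trimethoxyphenylacetylene with ClCO2Et.

Key step: step 5

Assumption: the target has no stereocentre, so the only stereochemical element is the C=C geometry of the aryloxycinnamate intermediates, drawn Z as expected from anti addition, with any minor E isomer removed by chromatography at the ester stage.

**Step 1**
Reactants: 1 3,4-dimethoxyphenol
Product: 2 2-bromo-4,5-dimethoxyphenol
Conditions: NBS (1.0 equiv), dry MeCN, −20 → 0 °C, dark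
Reagents that add atoms: N-bromosuccinimide, O=C1CCC(=O)N1Br
Why: Electrophilic aromatic bromination: the carbon ortho to OH and para to the 3-methoxy group is doubly activated and unhindered, whereas the other ortho carbon is wedged between two oxygen substituents, so one equivalent of NBS in the cold should brominate only there without oxidising the electron-rich ring.

**Step 2**
Reactants: 3 5-ethynyl-1,2,3-trimethoxybenzene; 4 ethyl chloroformate
Product: 6 ethyl 3-(3,4,5-trimethoxyphenyl)prop-2-ynoate, via lithium (3,4,5-trimethoxyphenyl)acetylide 5 (not isolated)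
Conditions: n-BuLi (1.05 equiv), THF, −78 °C; then ClCO2Et (1.5 equiv), −78 °C → rt
Reagents that add atoms: ethyl chloroformate (compound 4), CCOC(=O)Cl
Why: Deprotonation of the terminal alkyne and C-acylation of the lithium acetylide with a chloroformate is the standard route to arylpropiolates, and the excess of 4 and the low temperature keep a second acetylide from adding to the product ester.

**Step 3**
Reactants: 2 2-bromo-4,5-dimethoxyphenol; 6 ethyl 3-(3,4,5-trimethoxyphenyl)prop-2-ynoate
Product: 8 ethyl (Z)-3-(2-bromo-4,5-dimethoxyphenoxy)-3-(3,4,5-trimethoxyphenyl)prop-2-enoate, via potassium 2-bromo-4,5-dimethoxyphenoxide 7 (not isolated)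
Conditions: K2CO3 (0.5 equiv), dry DMF, 90 °C
Reagents that add atoms: none
Why: Oxa-Michael addition of a phenoxide to an alkynoate, in which oxygen attacks the carbon bearing ring B and the resulting vinyl anion is protonated anti to the incoming oxygen (trans-addition rule), placing the aryloxy and ester groups cis (Z), while the aryl bromide and methyl ethers are inert to K2CO3.

**Step 4**
Reactants: 8 ethyl (Z)-3-(2-bromo-4,5-dimethoxyphenoxy)-3-(3,4,5-trimethoxyphenyl)prop-2-enoate
Product: 10 (Z)-3-(2-bromo-4,5-dimethoxyphenoxy)-3-(3,4,5-trimethoxyphenyl)prop-2-enoic acid, via lithium carboxylate 9 (not isolated)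
Conditions: LiOH (3 equiv), THF/H2O 3:1, 40 °C; then 1 M HCl, 0 °C, pH 2–3
Reagents that add atoms: lithium hydroxide, [Li+].[OH-]
Why: Saponification (BAc2 hydrolysis) of the ethyl ester, after which the carboxylate charge shields C3 against hydroxide, and brief cold acidification frees the acid without hydrolysing the conjugated aryl enol ether or changing the Z geometry.

**Step 5**
Reactants: 10 (Z)-3-(2-bromo-4,5-dimethoxyphenoxy)-3-(3,4,5-trimethoxyphenyl)prop-2-enoic acid
Product: 12 8-bromo-5,6-dimethoxy-2-(3,4,5-trimethoxyphenyl)chromen-4-one, via acyl methanesulfonate 11 (not isolated)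
Conditions: P2O5/CH3SO3H (1:10 w/w), 25 → 45 °C; then ice/H2O
Reagents that add atoms: none
Why: P2O5 in CH3SO3H dehydrates acid 10 to the acyl methanesulfonate 11, whose ionisation gives an acylium ion that attacks the one free ortho carbon of ring A (future C4a, flanked by the O1-bearing C8a and the methoxy-bearing C5), and loss of the ring proton from the arenium ion restores aromaticity. The closest known reaction type is the acid-mediated intramolecular Friedel–Crafts acylation of 3-aryloxycinnamic acids to flavones (Ruhemann flavone synthesis), combined here with the familiar use of a halogen as a positional blocking group in Friedel–Crafts ring closures. Ring C closes as a six-membered ring by electrophilic aromatic substitution, formally 6-exo at the acyl carbon, with O1 and C2=C3 already in the tether and the C4=O bond left outside the ring. No stereocentre is created, and the Z descriptor disappears once C2=C3 is part of the ring. Two selectivities are needed, C4a over C8 on ring A and ring A over ring B: bromine occupies C8, the only other carbon of ring A within reach, and the Z geometry holds the acyl carbon next to the aryloxy group and away from C2'/C6' of ring B, while any geometry loss through protonation at C3 should still drain to 12 because closure on ring B would give a strained five-membered indenone lacking the hydroxypyrylium stabilisation of protonated 12. The temperature is capped near 45 °C to hold back ipso attack at C–Br, acid-induced loss of bromine and cleavage of the C5 methyl ether peri to the new carbonyl.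

**Step 6**
Reactants: 12 8-bromo-5,6-dimethoxy-2-(3,4,5-trimethoxyphenyl)chromen-4-one
Product: 13 Cerosilin B, 5,6-dimethoxy-2-(3,4,5-trimethoxyphenyl)chromen-4-one
Conditions: Pd(PPh3)4 (5 mol %), HCO2Na (3 equiv), DMF, 100 °C, Ar
Reagents that add atoms: none
Why: Palladium-catalysed transfer hydrodehalogenation, in which zerovalent palladium inserts into C8–Br, formate replaces bromide and loses CO2 to leave an arylpalladium hydride that reductively eliminates C8–H, while C2=C3 (a vinylogous ester inside the pyranone, disubstituted at C2), the ketone and the five methyl ethers are not touched by this hydride source.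

**Compound list**
1 | 3,4-dimethoxyphenol | COc1ccc(O)cc1OC | starting material
2 | 2-bromo-4,5-dimethoxyphenol | COc1cc(O)c(Br)cc1OC | intermediate
3 | 5-ethynyl-1,2,3-trimethoxybenzene | C#Cc1cc(OC)c(OC)c(OC)c1 | starting material
4 | ethyl chloroformate | CCOC(=O)Cl | starting material
5 | lithium (3,4,5-trimethoxyphenyl)acetylide, formed in the flask | [Li+].[C-]#Cc1cc(OC)c(OC)c(OC)c1 | intermediate
6 | ethyl 3-(3,4,5-trimethoxyphenyl)prop-2-ynoate | CCOC(=O)C#Cc1cc(OC)c(OC)c(OC)c1 | intermediate
7 | potassium 2-bromo-4,5-dimethoxyphenoxide, formed in the flask | [K+].[O-]c1cc(OC)c(OC)cc1Br | intermediate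
8 | ethyl (Z)-3-(2-bromo-4,5-dimethoxyphenoxy)-3-(3,4,5-trimethoxyphenyl)prop-2-enoate | CCOC(=O)/C=C(\Oc1cc(OC)c(OC)cc1Br)c1cc(OC)c(OC)c(OC)c1 | intermediate
9 | lithium (Z)-3-(2-bromo-4,5-dimethoxyphenoxy)-3-(3,4,5-trimethoxyphenyl)prop-2-enoate, formed in the flask | [Li+].[O-]C(=O)/C=C(\Oc1cc(OC)c(OC)cc1Br)c1cc(OC)c(OC)c(OC)c1 | intermediate
10 | (Z)-3-(2-bromo-4,5-dimethoxyphenoxy)-3-(3,4,5-trimethoxyphenyl)prop-2-enoic acid | OC(=O)/C=C(\Oc1cc(OC)c(OC)cc1Br)c1cc(OC)c(OC)c(OC)c1 | intermediate
11 | (Z)-3-(2-bromo-4,5-dimethoxyphenoxy)-3-(3,4,5-trimethoxyphenyl)prop-2-enoyl methanesulfonate (mixed anhydride), formed in the flask | CS(=O)(=O)OC(=O)/C=C(\Oc1cc(OC)c(OC)cc1Br)c1cc(OC)c(OC)c(OC)c1 | intermediate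
12 | 8-bromo-5,6-dimethoxy-2-(3,4,5-trimethoxyphenyl)chromen-4-one | COc1cc(-c2cc(=O)c3c(OC)c(OC)cc(Br)c3o2)cc(OC)c1OC | intermediate
13 | Cerosilin B, 5,6-dimethoxy-2-(3,4,5-trimethoxyphenyl)chromen-4-one | COc1cc(-c2cc(=O)c3c(OC)c(OC)ccc3o2)cc(OC)c1OC | target

**Totals**
Total step count: 6
Longest linear sequence: 5 (steps 1, 3, 4, 5, 6 or steps 2, 3, 4, 5, 6)

**Steps most likely to fail**

1. Step 5 (key step).
   - What may go wrong: the attacked carbon is crowded, and its neighbouring methoxy group must twist out of plane. Several processes can therefore compete: acylation of the activated ring B after acid-induced loss of the Z geometry, ipso attack at the brominated carbon with expulsion or migration of bromine, and protodebromination before ring closure, which would redirect closure to the para position. The methyl ether peri to the carbonyl may also be cleaved.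
   - Fallback: it sets out from 1 and 6 and comes back at 13. The regiochemistry is handed to directed ortho-metalation instead of a blocking group, and ring C is closed at O1–C2.
   - Phenol 1 is protected (MOMCl, i-Pr2NEt, CH2Cl2) as 1,2-dimethoxy-4-(methoxymethoxy)benzene F1.
   - n-BuLi in THF at 0 °C should remove the proton between the two coordinating oxygen substituents to give [2,3-dimethoxy-6-(methoxymethoxy)phenyl]lithium F2.
   - Ester 6 is converted (MeNHOMe·HCl, i-PrMgCl, THF, −20 °C) into the Weinreb amide N-methoxy-N-methyl-3-(3,4,5-trimethoxyphenyl)prop-2-ynamide F3.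
   - F3 acylates F2 at −78 °C (aqueous NH4Cl quench) to give 1-[2,3-dimethoxy-6-(methoxymethoxy)phenyl]-3-(3,4,5-trimethoxyphenyl)prop-2-yn-1-one F4.
   - HCl in MeOH removes the acetal to give 1-(6-hydroxy-2,3-dimethoxyphenyl)-3-(3,4,5-trimethoxyphenyl)prop-2-yn-1-one F5.
   - DMAP catalysis in DMF should then close the ring by 6-endo-dig oxa-Michael addition to 13.

2. Step 3.
   - What may go wrong: the conjugate addition may be sluggish, because the ortho-bromophenoxide is hindered and weakly nucleophilic and the alkynoate is deactivated by the donor-rich ring B. Forcing conditions invite hydration of the triple bond by adventitious water, ester cleavage and erosion of the alkene geometry.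
   - Fallback: it sets out from 3 (through acetylide 5) and 2 and comes back at 10. A more electrophilic acceptor replaces the ester.
   - Acetylide 5 is formylated with DMF (THF, −78 °C → rt, reverse quench into cold 1 M HCl) to 3-(3,4,5-trimethoxyphenyl)prop-2-ynal F6.
   - Phenol 2 should add to F6 at room temperature (DABCO cat., MeCN) to give (Z)-3-(2-bromo-4,5-dimethoxyphenoxy)-3-(3,4,5-trimethoxyphenyl)prop-2-enal F7.
   - Pinnick oxidation (NaClO2, NaH2PO4, 2-methylbut-2-ene, t-BuOH/H2O) then delivers acid 10 directly, so step 4 is bypassed as well.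

3. Step 4.
   - What may go wrong: the substrate is a vinylogous aryl ester. Hydroxide may attack C3 and expel the aryloxide in competition with attack at the ester carbonyl, and the fragment left behind would then decarboxylate.
   - Fallback: it sets out from 3 (through acetylide 5) and 2 and comes back at 10. The ester is chosen so that it is cleaved by acid and no nucleophilic base is used.
   - Acetylide 5 is trapped with Boc2O (THF, −78 °C → rt, aqueous NH4Cl) as tert-butyl 3-(3,4,5-trimethoxyphenyl)prop-2-ynoate F8.
   - Phenol 2 is added as in step 3 to give tert-butyl (Z)-3-(2-bromo-4,5-dimethoxyphenoxy)-3-(3,4,5-trimethoxyphenyl)prop-2-enoate F9.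
   - Acidolysis (CF3CO2H, CH2Cl2, 0 °C → rt) gives acid 10.

**Further compounds**
F1 | step 5 | 1,2-dimethoxy-4-(methoxymethoxy)benzene | COCOc1ccc(OC)c(OC)c1
F2 | step 5 | [2,3-dimethoxy-6-(methoxymethoxy)phenyl]lithium | [Li]c1c(OC)c(OC)ccc1OCOC
F3 | step 5 | N-methoxy-N-methyl-3-(3,4,5-trimethoxyphenyl)prop-2-ynamide | CON(C)C(=O)C#Cc1cc(OC)c(OC)c(OC)c1
F4 | step 5 | 1-[2,3-dimethoxy-6-(methoxymethoxy)phenyl]-3-(3,4,5-trimethoxyphenyl)prop-2-yn-1-one | COCOc1ccc(OC)c(OC)c1C(=O)C#Cc1cc(OC)c(OC)c(OC)c1
F5 | step 5 | 1-(6-hydroxy-2,3-dimethoxyphenyl)-3-(3,4,5-trimethoxyphenyl)prop-2-yn-1-one | COc1ccc(O)c(C(=O)C#Cc2cc(OC)c(OC)c(OC)c2)c1OC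
F6 | step 3 | 3-(3,4,5-trimethoxyphenyl)prop-2-ynal | O=CC#Cc1cc(OC)c(OC)c(OC)c1
F7 | step 3 | (Z)-3-(2-bromo-4,5-dimethoxyphenoxy)-3-(3,4,5-trimethoxyphenyl)prop-2-enal | O=C/C=C(\Oc1cc(OC)c(OC)cc1Br)c1cc(OC)c(OC)c(OC)c1
F8 | step 4 | tert-butyl 3-(3,4,5-trimethoxyphenyl)prop-2-ynoate | CC(C)(C)OC(=O)C#Cc1cc(OC)c(OC)c(OC)c1
F9 | step 4 | tert-butyl (Z)-3-(2-bromo-4,5-dimethoxyphenoxy)-3-(3,4,5-trimethoxyphenyl)prop-2-enoate | CC(C)(C)OC(=O)/C=C(\Oc1cc(OC)c(OC)cc1Br)c1cc(OC)c(OC)c(OC)c1
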